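**Retrosynthetic overview**
1. The target comes from a macrocyclic C10 sulfone methyl ester by ester hydrolysis and replacement of C10–SO2Ph by C10–H. The fourteen-membered ring is closed last, at C9–C10, by attack of the C10 allyl-sulfone carbanion on a C9 allylic chloride.
2. The Z-enoate C3=C4 comes from a Still–Gennari olefination of a C3 aldehyde with an α-homoprenyl phosphonoacetate. The E-C7=C8 bond and the C9–Cl end of that phosphonate come from SeO2 oxidation.
3. C1 (R) is set by a rhodium-catalysed asymmetric 1,4-addition of the 6-methylhepta-1,5-dien-2-yl boronate to an E-enal.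
4. Key sequence: 4-methylanisole supplies C10–C14, C1, the C12 methyl and the Z-C11=C12 bond. It is dearomatised by Birch reduction, and the β,γ-enone is then cut by Baeyer–Villiger oxidation between the carbonyl and the allylic carbon.
5. Ring order: the six-membered ring of the arene becomes a seven-membered allylic lactone, which is opened, and the fourteen-membered carbocycle is then closed.

Assumption: locants C1–C14 follow the ring atoms of the target SMILES, starting at the stereocentre (C1). C4 bears CO2H, and C8 and C12 bear CH3. The target is 1R, C3=C4 Z, C7=C8 E, C11=C12 Z.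

**Step 1**
Reactants: 1 4-methylanisole
Product: 3 4-methylcyclohex-3-en-1-one, via 1-methoxy-4-methylcyclohexa-1,4-diene 2 (not isolated)
Conditions: Li (2.5 equiv), NH3(l)/THF/t-BuOH, −78 to −33 °C; evaporate; (CO2H)2 (cat.), THF/H2O, 23 °C
Reagents that add atoms: water, O
Why: Birch reduction keeps the OMe- and Me-bearing carbons sp2 and gives the 1,4-diene, mild enol-ether hydrolysis gives the unconjugated β,γ-enone, and the ring C=C is necessarily cis and later becomes Z-C11=C12.

**Step 2**
Reactants: 3 4-methylcyclohex-3-en-1-one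
Product: 4 5-methyl-4,7-dihydrooxepin-2(3H)-one
Conditions: (Me3SiO)2 (1.5 equiv), SnCl4 (20 mol %), trans-1,2-(TsNH)2C6H10 (20 mol %), 4 Å MS, CH2Cl2, −20 °C
Reagents that add atoms: bis(trimethylsilyl) peroxide, C[Si](C)(C)OO[Si](C)(C)C
Why: In this aprotic Lewis-acid Baeyer–Villiger oxidation the ketone is activated and the alkene is not, and the allylic CH2 migrates in preference to the plain CH2, so oxygen enters between C1 and C10 and the cis ring alkene is kept.

**Step 3**
Reactants: 4 5-methyl-4,7-dihydrooxepin-2(3H)-one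
Product: 5 (4Z)-6-hydroxy-4-methylhex-4-enal (in equilibrium with its seven-membered lactol)
Conditions: i-Bu2AlH (1.05 equiv), CH2Cl2, −78 °C; aq. potassium sodium tartrate
Reagents that add atoms: none
Why: Partial lactone reduction stops at the tetrahedral aluminium hemiacetal at −78 °C and releases the hydroxy aldehyde only on work-up.

**Step 4**
Reactants: 5 (4Z)-6-hydroxy-4-methylhex-4-enal
Product: 6 (2E,6Z)-8-hydroxy-6-methylocta-2,6-dienal
Conditions: Ph3P=CHCHO (1.1 equiv), toluene, 70 °C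
Reagents that add atoms: (triphenylphosphoranylidene)acetaldehyde, O=CC=P(c1ccccc1)(c1ccccc1)c1ccccc1
Why: The Wittig reaction of the stabilised formyl ylide with the open aldehyde form is E-selective and adds C2 and C3.

**Step 5**
Reactants: 6 (2E,6Z)-8-hydroxy-6-methylocta-2,6-dienal
Product: 8 (2E,6Z)-6-methyl-8-(phenylsulfonyl)octa-2,6-dienal, via (2E,6Z)-8-bromo-6-methylocta-2,6-dienal 7 (not isolated)
Conditions: PBr3 (0.4 equiv), Et2O, −10 °C; crude 7, PhSO2Na (1.3 equiv), DMF, 0 to 23 °C
Reagents that add atoms: phosphorus tribromide, BrP(Br)Br (bromine of 7); sodium benzenesulfinate, [Na+].[O-]S(=O)c1ccccc1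
Why: Bromination and S-alkylation of the soft sulfinate are both SN2 displacements at the primary allylic carbon, so the Z alkene is untouched.

**Step 6**
Reactants: 9 6-methylhept-5-en-2-one
Product: 10 6-methylhepta-1,5-dien-2-yl trifluoromethanesulfonate
Conditions: LiN(i-Pr)2 (1.05 equiv), THF, −78 °C; PhNTf2, −78 to 0 °C
Reagents that add atoms: N-phenylbis(trifluoromethanesulfonimide), O=S(=O)(N(c1ccccc1)S(=O)(=O)C(F)(F)F)C(F)(F)F
Why: Kinetic deprotonation at the methyl group followed by O-triflation fixes the 1,1-disubstituted alkene that becomes C15=CH2.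

**Step 7**
Reactants: 10 6-methylhepta-1,5-dien-2-yl trifluoromethanesulfonate
Product: 11 2-(6-methylhepta-1,5-dien-2-yl)-4,4,5,5-tetramethyl-1,3,2-dioxaborolane
Conditions: B2pin2 (1.1 equiv), PdCl2(PPh3)2 (3 mol %), PPh3 (6 mol %), KOPh (1.5 equiv), toluene, 50 °C
Reagents that add atoms: bis(pinacolato)diboron, CC1(C)OB(OC1(C)C)B1OC(C)(C)C(C)(C)O1
Why: Miyaura borylation of an alkenyl triflate proceeds without moving the double bond.

**Step 8**
Reactants: 8 (2E,6Z)-6-methyl-8-(phenylsulfonyl)octa-2,6-dienal; 11 2-(6-methylhepta-1,5-dien-2-yl)-4,4,5,5-tetramethyl-1,3,2-dioxaborolane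
Product: 12 (3R,6Z)-6-methyl-3-(6-methylhepta-1,5-dien-2-yl)-8-(phenylsulfonyl)oct-6-enal
Conditions: [RhCl(C2H4)2]2 (2.5 mol %), (S,S)-Ph-bod* [(1S,4S)-2,5-diphenylbicyclo[2.2.2]octa-2,5-diene] (5.5 mol %), KOH (20 mol %), 1,4-dioxane/H2O 10:1, 30 °C
Reagents that add atoms: none
Why: In this Hayashi–Miyaura asymmetric 1,4-addition the chiral diene–rhodium alkenyl species is expected, by analogy with (S)-BINAP and E-configured acyclic acceptors, to add to the Re face of C3 of the E-enal, which sets the only stereocentre as R (C1 of the target), and water protonates the enolate.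

**Step 9**
Reactants: 13 methyl 2-[bis(2,2,2-trifluoroethoxy)phosphoryl]acetate; 14 5-bromo-2-methylpent-2-ene
Product: 15 methyl 2-[bis(2,2,2-trifluoroethoxy)phosphoryl]-6-methylhept-5-enoate (racemic)
Conditions: NaH (1.0 equiv), DMSO/THF, 0 °C; 14, NaI (10 mol %), 50 °C
Reagents that add atoms: none
Why: SN2 alkylation of the phosphonate-stabilised carbanion forms C4–C5, and the racemic centre at C4 is erased in step 12.

**Step 10**
Reactants: 15 methyl 2-[bis(2,2,2-trifluoroethoxy)phosphoryl]-6-methylhept-5-enoate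
Product: 16 methyl (5E)-2-[bis(2,2,2-trifluoroethoxy)phosphoryl]-7-hydroxy-6-methylhept-5-enoate
Conditions: SeO2 (20 mol %), t-BuOOH (2.5 equiv), salicylic acid (10 mol %), CH2Cl2, 0 to 23 °C
Reagents that add atoms: tert-butyl hydroperoxide, CC(C)(C)OO
Why: Catalytic SeO2 allylic oxidation (ene reaction, then [2,3]-shift) hydroxylates only the E-methyl group of the prenyl end, which fixes E-C7=C8 and oxygenates C9.

**Step 11**
Reactants: 16 methyl (5E)-2-[bis(2,2,2-trifluoroethoxy)phosphoryl]-7-hydroxy-6-methylhept-5-enoate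
Product: 17 methyl (5E)-2-[bis(2,2,2-trifluoroethoxy)phosphoryl]-7-chloro-6-methylhept-5-enoate
Conditions: NCS (1.2 equiv), Me2S (1.3 equiv), CH2Cl2, −30 to 0 °C
Reagents that add atoms: N-chlorosuccinimide, O=C1CCC(=O)N1Cl
Why: Corey–Kim chlorination converts the primary allylic alcohol by SN2 under neutral conditions, without allylic shift and without touching the phosphonate.

**Step 12**
Reactants: 12 (3R,6Z)-6-methyl-3-(6-methylhepta-1,5-dien-2-yl)-8-(phenylsulfonyl)oct-6-enal; 17 methyl (5E)-2-[bis(2,2,2-trifluoroethoxy)phosphoryl]-7-chloro-6-methylhept-5-enoate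
Product: 18 methyl (2Z,5R,8Z)-2-[(3E)-5-chloro-4-methylpent-3-en-1-yl]-8-methyl-5-(6-methylhepta-1,5-dien-2-yl)-10-(phenylsulfonyl)deca-2,8-dienoate
Conditions: 17, KN(SiMe3)2 (1.0 equiv), 18-crown-6 (4 equiv), THF, −78 °C; then 12
Reagents that add atoms: none
Why: Still–Gennari olefination eliminates fast and irreversibly from the kinetic adduct and places C2 cis to the ester (Z), while at −78 °C the stabilised anion attacks neither the allylic chloride nor the sulfone CH2.

**Step 13**
Reactants: 18 methyl (2Z,5R,8Z)-2-[(3E)-5-chloro-4-methylpent-3-en-1-yl]-8-methyl-5-(6-methylhepta-1,5-dien-2-yl)-10-(phenylsulfonyl)deca-2,8-dienoate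
Product: 19 methyl (1Z,4R,7Z,11E)-7,11-dimethyl-4-(6-methylhepta-1,5-dien-2-yl)-9-(phenylsulfonyl)cyclotetradeca-1,7,11-triene-1-carboxylate (mixture at C9 of this name)
Conditions: KN(SiMe3)2 (1.2 equiv), THF (2 mM, syringe-pump addition of 18), −40 to 0 °C
Reagents that add atoms: none
Why: The allyl-sulfone CH2 is the most acidic site, and its carbanion closes the fourteen-membered ring by intramolecular SN2 at the primary allylic chloride; the new sulfone-bearing centre is uncontrolled and is removed in step 15.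

**Step 14**
Reactants: 19 macrocyclic sulfone methyl ester
Product: 20 (1Z,4R,7Z,11E)-7,11-dimethyl-4-(6-methylhepta-1,5-dien-2-yl)-9-(phenylsulfonyl)cyclotetradeca-1,7,11-triene-1-carboxylic acid
Conditions: LiOH (6 equiv), THF/MeOH/H2O 3:1:1, 45 °C; 1 M HCl
Reagents that add atoms: lithium hydroxide, [Li+].[OH-]
Why: Saponification is placed before the hydride step so that the enoate meets the hydride only as its unreactive carboxylate, and the C1 centre has no acidic hydrogen next to it.

**Step 15**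
Reactants: 20 macrocyclic sulfone acid
Product: 21 (1Z,4R,7Z,11E)-7,11-dimethyl-4-(6-methylhepta-1,5-dien-2-yl)cyclotetradeca-1,7,11-triene-1-carboxylic acid (target)
Conditions: PdCl2(dppp) (5 mol %), LiHBEt3 (4 equiv), THF, 0 °C; 1 M HCl
Reagents that add atoms: none
Why: In this palladium-catalysed hydride desulfonylation zerovalent palladium ionises the allylic sulfone, hydride goes to the secondary C10 end of the π-allyl and not to the tertiary C12 end, and the C12 substituents do not exchange, so position and Z geometry of C11=C12 are kept.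

**Compound list**
1 | 4-methylanisole | COc1ccc(C)cc1 | starting material
2 | 1-methoxy-4-methylcyclohexa-1,4-diene | COC1=CCC(C)=CC1 | intermediate
3 | 4-methylcyclohex-3-en-1-one | O=C1CC=C(C)CC1 | intermediate
4 | 5-methyl-4,7-dihydrooxepin-2(3H)-one | O=C1CCC(C)=CCO1 | intermediate
5 | (4Z)-6-hydroxy-4-methylhex-4-enal | O=CCC/C(C)=C\CO | intermediate
6 | (2E,6Z)-8-hydroxy-6-methylocta-2,6-dienal | O=C/C=C/CC/C(C)=C\CO | intermediate
7 | (2E,6Z)-8-bromo-6-methylocta-2,6-dienal | O=C/C=C/CC/C(C)=C\CBr | intermediate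
8 | (2E,6Z)-6-methyl-8-(phenylsulfonyl)octa-2,6-dienal | O=C/C=C/CC/C(C)=C\CS(=O)(=O)c1ccccc1 | intermediate
9 | 6-methylhept-5-en-2-one | CC(=O)CCC=C(C)C | starting material
10 | 6-methylhepta-1,5-dien-2-yl trifluoromethanesulfonate | C=C(CCC=C(C)C)OS(=O)(=O)C(F)(F)F | intermediate
11 | 2-(6-methylhepta-1,5-dien-2-yl)-4,4,5,5-tetramethyl-1,3,2-dioxaborolane | C=C(CCC=C(C)C)B1OC(C)(C)C(C)(C)O1 | intermediate
12 | (3R,6Z)-6-methyl-3-(6-methylhepta-1,5-dien-2-yl)-8-(phenylsulfonyl)oct-6-enal | C=C(CCC=C(C)C)[C@H](CC/C(C)=C\CS(=O)(=O)c1ccccc1)CC=O | intermediate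
13 | methyl 2-[bis(2,2,2-trifluoroethoxy)phosphoryl]acetate | COC(=O)CP(=O)(OCC(F)(F)F)OCC(F)(F)F | starting material
14 | 5-bromo-2-methylpent-2-ene | CC(C)=CCCBr | starting material
15 | methyl 2-[bis(2,2,2-trifluoroethoxy)phosphoryl]-6-methylhept-5-enoate | COC(=O)C(CCC=C(C)C)P(=O)(OCC(F)(F)F)OCC(F)(F)F | intermediate
16 | methyl (5E)-2-[bis(2,2,2-trifluoroethoxy)phosphoryl]-7-hydroxy-6-methylhept-5-enoate | COC(=O)C(CC/C=C(\C)CO)P(=O)(OCC(F)(F)F)OCC(F)(F)F | intermediate
17 | methyl (5E)-2-[bis(2,2,2-trifluoroethoxy)phosphoryl]-7-chloro-6-methylhept-5-enoate | COC(=O)C(CC/C=C(\C)CCl)P(=O)(OCC(F)(F)F)OCC(F)(F)F | intermediate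
18 | methyl (2Z,5R,8Z)-2-[(3E)-5-chloro-4-methylpent-3-en-1-yl]-8-methyl-5-(6-methylhepta-1,5-dien-2-yl)-10-(phenylsulfonyl)deca-2,8-dienoate | C=C(CCC=C(C)C)[C@H](CC/C(C)=C\CS(=O)(=O)c1ccccc1)C/C=C(\C(=O)OC)CC/C=C(\C)CCl | intermediate
19 | methyl (1Z,4R,7Z,11E)-7,11-dimethyl-4-(6-methylhepta-1,5-dien-2-yl)-9-(phenylsulfonyl)cyclotetradeca-1,7,11-triene-1-carboxylate | C=C(CCC=C(C)C)[C@H]1C/C=C(\C(=O)OC)CC/C=C(\C)CC(S(=O)(=O)c2ccccc2)/C=C(/C)CC1 | intermediate
20 | (1Z,4R,7Z,11E)-7,11-dimethyl-4-(6-methylhepta-1,5-dien-2-yl)-9-(phenylsulfonyl)cyclotetradeca-1,7,11-triene-1-carboxylic acid | C=C(CCC=C(C)C)[C@H]1C/C=C(\C(=O)O)CC/C=C(\C)CC(S(=O)(=O)c2ccccc2)/C=C(/C)CC1 | intermediate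
21 | (1Z,4R,7Z,11E)-7,11-dimethyl-4-(6-methylhepta-1,5-dien-2-yl)cyclotetradeca-1,7,11-triene-1-carboxylic acid | C=C(CCC=C(C)C)[C@H]1C/C=C(\C(=O)O)CC/C=C(\C)CC/C=C(/C)CC1 | target

**Step count**
Total step count: 15.
Longest linear sequence: 10 steps (steps 1, 2, 3, 4, 5, 8, 12, 13, 14, 15; 1 → 3 → 4 → 5 → 6 → 8 → 12 → 18 → 19 → 20 → 21).

**Steps most likely to fail**

Step 8 is the least secure. A 1,1-disubstituted alkenyl boronate on a β-alkyl enal may give 1,2-addition, slow transmetalation or modest ee. The fallback sets out from 8 and 10, comes back at 12 and makes step 7 unnecessary. NaBH4/CeCl3 in MeOH at −78 °C reduces 8 to (2E,6Z)-6-methyl-8-(phenylsulfonyl)octa-2,6-dien-1-ol F4. An enantioselective redox-relay Heck alkenylation of F4 with triflate 10 follows, using Pd(CH3CN)2(OTs)2 and the enantiomer of 4-tert-butyl-2-[5-(trifluoromethyl)pyridin-2-yl]-4,5-dihydrooxazole that is matched to Re-face insertion, with 3 Å MS in DMA at 23 °C. This puts the alkenyl group on C3, and chain-walking of the palladium hydride to the carbinol carbon releases aldehyde 12 directly.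

Step 13 may suffer from oligomerisation, SN2' attack or competing deprotonation of the enoate. The fallback sets out from 12 and 17, comes back at 19 and moves the ring closure to C3=C4.
- HC(OMe)3 with catalytic TsOH converts 12 into (3R,6Z)-1,1-dimethoxy-6-methyl-3-(6-methylhepta-1,5-dien-2-yl)-8-(phenylsulfonyl)oct-6-ene F5.
- n-BuLi deprotonates the sulfone of F5. The carbanion is alkylated intermolecularly by chloride 17, whose phosphonate CH is held as its anion by one extra equivalent of KN(SiMe3)2, giving the open-chain acetal phosphonate sulfone F6.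
- Aqueous oxalic acid in THF frees the open-chain aldehyde phosphonate sulfone F7.
- KN(SiMe3)2/18-crown-6 in THF at high dilution and −78 °C closes the ring by an intramolecular Still–Gennari olefination to give 19.

Step 2 may give alkene epoxidation, acid-induced conjugation of the enone or ionisation of the allylic lactone. The fallback sets out from 3 and comes back at 5.
- KN(SiMe3)2 deprotonates the doubly activated C2 of 3, and 2-(phenylsulfonyl)-3-phenyloxaziridine gives 2-hydroxy-4-methylcyclohex-3-en-1-one F1.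
- Pb(OAc)4 in MeOH cleaves the same ring bond and gives methyl (4Z)-4-methyl-6-oxohex-4-enoate F2.
- Immediate NaBH4/CeCl3 reduction gives methyl (4Z)-6-hydroxy-4-methylhex-4-enoate F3.
- i-Bu2AlH (2.1 equiv) at −78 °C reduces the ester to 5.

**Further compounds**
F1 | step 2 | 2-hydroxy-4-methylcyclohex-3-en-1-one | O=C1C(O)C=C(C)CC1
F2 | step 2 | methyl (4Z)-4-methyl-6-oxohex-4-enoate | COC(=O)CC/C(C)=C\C=O
F3 | step 2 | methyl (4Z)-6-hydroxy-4-methylhex-4-enoate | COC(=O)CC/C(C)=C\CO
F4 | step 8 | (2E,6Z)-6-methyl-8-(phenylsulfonyl)octa-2,6-dien-1-ol | OC/C=C/CC/C(C)=C\CS(=O)(=O)c1ccccc1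
F5 | step 13 | (3R,6Z)-1,1-dimethoxy-6-methyl-3-(6-methylhepta-1,5-dien-2-yl)-8-(phenylsulfonyl)oct-6-ene | C=C(CCC=C(C)C)[C@H](CC/C(C)=C\CS(=O)(=O)c1ccccc1)CC(OC)OC
F6 | step 13 | open-chain acetal phosphonate sulfone (C9–C10 bond made, C3 as dimethyl acetal) | C=C(CCC=C(C)C)[C@H](CC/C(C)=C\C(C/C(C)=C/CCC(C(=O)OC)P(=O)(OCC(F)(F)F)OCC(F)(F)F)S(=O)(=O)c1ccccc1)CC(OC)OC
F7 | step 13 | open-chain aldehyde phosphonate sulfone | C=C(CCC=C(C)C)[C@H](CC/C(C)=C\C(C/C(C)=C/CCC(C(=O)OC)P(=O)(OCC(F)(F)F)OCC(F)(F)F)S(=O)(=O)c1ccccc1)CC=O
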